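## Analysis of the target

Kadsurenin D is a bicyclo[3.2.1]oct-2-ene-4,8-dione. Numbering used throughout: C1 is the allyl-bearing bridgehead, C2=C3 the enol ether (OMe on C3), C4 the enone carbonyl, C5 the CH bridgehead, C6 the aryl carbon, C7 the methyl carbon and C8 the bridging ketone. The skeleton is a cyclopentanone (C8, C1, C7, C6, C5) spanned from C1 to C5 by the unit C2=C3(OMe)–C4(=O), which closes the six-membered ring C1–C2–C3–C4–C5–C8. There are four contiguous stereocentres: quaternary C1, then C7, C6 and C5. On the cyclopentanone the C7 methyl lies on the face that carries the three-carbon bridge, the C6 aryl group on the opposite face (trans to methyl), and the C1 allyl group trans to the methyl; C5 is tied to C1 by the bridge. The C4/C8 1,3-diketone cannot enolise through the bridgehead C5, so nucleophilic bases can cleave it by retro-Claisen reaction. The enol ether, the terminal alkene and the electron-rich arene limit the use of strong acids and oxidants. The hard part is the quaternary C1, flanked by C8=O and two further stereocentres, together with the bridging bond. The route rests on one feature: seen from the C8 ketone, the α-carbon C1 carries allyl and the β-carbon C7 carries methyl, trans to each other. That is the pattern left when a nucleophile adds to the β-carbon and an electrophile to the α-carbon of a C1=C7 enone, with the C6 aryl group next door to steer the first addition.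

## Retrosynthetic reasoning

**C4–C5 (24 ⇒ 22).** The bridged diketone is made last, because it is the most fragile function. In 22 the C8 ketone has only one enolisable position, C5, since C1 is quaternary. Enolate 23 can therefore only form at C5, and its attack on the acyl carbon C4 closes the six-membered ring. The acyl donor is an aryl ester: the aryloxide it releases is too weak a nucleophile to reopen a diketone that cannot protect itself by enolate formation. The configuration at C5 follows from C1, since the arm can only reach one face.

**Ester exchange (22 ⇒ 21 ⇒ 20).** The aryl ester cannot be present during the key step. In enolate 19 the oxygen on C8 is joined to the ester carbon C4 through four sp2 atoms with a cis double bond, the geometry of a coumarin-type lactonisation. An aryloxide leaving group would let that oxygen close a fused 2-pyranone before C1 is alkylated. The carboxyl group is therefore carried as a tert-butyl ester, which resists acyl transfer, and is converted to the aryl ester only after C1 is quaternary.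

**C7–CH3 and C1–allyl (20 ⇒ 16 + 17 + 18).** Both bonds are cut at once. The forward reaction adds methyl from 17 to C7 of enone 16 and traps enolate 19 with 18 at C1. Cutting here removes two stereocentres and the quaternary carbon in one operation and leaves C6 as the only stereocentre of the precursor. The step must add trans to the aryl group, alkylate carbon C1 of a delocalised anion, and keep the acrylate geometry.

**C1–C2 (16 ⇒ 8 + 15).** The arm is attached to the enone α-carbon by a Stille coupling of α-iodoenone 8 with alkenylstannane 15. The coupling is neutral, which matters because the C6–H of every 4-arylcyclopentenone in this route is allylic, benzylic and γ to the ketone. It also transfers the alkene geometry unchanged.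

**Stannane (15 ⇒ 14 ⇒ 12 ⇒ 10 + 11; 10 ⇒ 9).** The tin sits cis to the ester. That geometry is the one a metal chelate of the formylated ester 12 enforces, so O-sulfonylation of chelate 13 and palladium-catalysed exchange of the sulfonate in 14 for tin give 15. The three carbons C4, C3 and C2 come from 9 (through 10) and formate 11.

**Iodoenone (8 ⇒ 7 ⇒ 5 ⇒ 4 ⇒ 1 + 2).** α-Iodination of 7 gives 8. Enone 7 is not made by dehydrogenating a saturated ketone, because that would require telling two α-methylene groups apart. Instead the aryl group of 2 is added to silyloxy enone 1 trans to the silyloxy group (via 3 to 4). The oxygen is then removed on the other side of the ketone (5, via mesylate 6). The double bond can only form away from the aryl carbon, and the stereocentre of 1 is exchanged for C6 with full regiochemical certainty.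

## Alternatives that were turned down

**Alternative 1:** Disconnection of C1–C2 and C4–C5, so that the six-membered ring is annulated onto a symmetric dione. In the forward key step 2-allylcyclopentane-1,3-dione A2 adds through C1 to acrolein A3, and a chiral amine–thiourea catalyst directs the aldol of one of the two enantiotopic α-carbons onto the aldehyde. The product is the bicyclic hydroxy dione A1. In its favour: the whole bicycle, the quaternary C1 and C5 arise in one catalytic step from achiral commodity materials. On speed to the ring system and on catalytic asymmetry it is stronger than the chosen route. Against it: A1 has a carbonyl at C7, a methylene at C6, a saturated C2–C3 and no oxygen at C3. The C7 and C8 ketones would have to be told apart, C7=O turned into C7–CH3, an aryl group brought to C6 trans to it, C4–OH oxidised, and C3 oxidised and methylated. That is a long sequence of selective operations on a compact skeleton with three carbonyl-type groups. The chosen route is slower to the ring but carries every substituent in its final oxidation state from the start.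

**Alternative 2:** Disconnection of C1–C2 by palladium enolate alkenylation. The substrate is cyclopentanone A5, which carries the bromo enol ether arm on C5 and allyl on C1. Zerovalent palladium inserts into the C2–Br bond and the C8 enolate couples at C1 to give the bridged silyl ether A4. In its favour: the ring closure and the quaternary centre are formed together, and the C1 configuration is fixed by the geometry of the ring, not by facial selectivity. On that point it is more certain than the chosen route. C4 is also at the alcohol level during the closure, so no acyl transfer can interfere. Against it: A5 needs five stereocentres, one of which (C4) is later destroyed. Its C8 ketone has two tertiary α-positions, and enolisation at C5 would expel the β-silyloxy group, so the base must find C1 selectively. Desilylation and oxidation then add two steps after the key step. The chosen route instead sets C7 and C1 in one operation on a precursor with a single stereocentre.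

**Alternative 3:** Disconnection of C6–C7 and C1–allyl by an interrupted Nazarov cyclisation. A Lewis acid closes the E,E-dienone A7 by conrotatory 4π-electrocyclisation, and allyltrimethylsilane A8 captures the oxyallyl cation at C1 to give cyclopentanone A6. In its favour: the five-membered ring and three stereocentres come in one step from an acyclic dienone that an aldol condensation would supply, and the conrotatory closure guarantees the trans C6/C7 relationship. In ring construction it is stronger than the chosen route. Against it: absolute control needs a chiral Lewis acid, and A7 offers no two-point binding site next to the ketone. The electron-rich aryl group stabilises the pentadienyl cation and slows the closure. The allylsilane must attack the more substituted terminus C1, not C5. The propanoate arm of A6 still lacks the C2=C3 double bond and the C3 oxygen, which must be introduced after the bicycle is closed. The chosen route takes its absolute configuration from a defined building block and needs no late oxidation.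

Key step: step 10

Assumption: enantiopure (4S)-4-[(tert-butyldimethylsilyl)oxy]cyclopent-2-en-1-one (1) and a THF solution of Grignard reagent 2 are taken as commercial.

## Route

Step 1
Reactants: 1 (4S)-4-[(tert-butyldimethylsilyl)oxy]cyclopent-2-en-1-one; 2 (3,4-dimethoxyphenyl)magnesium bromide
Product: 4 (3R,4S)-4-[(tert-butyldimethylsilyl)oxy]-3-(3,4-dimethoxyphenyl)cyclopentan-1-one, via trimethylsilyl enol ether 3 (not isolated)
Conditions: 2 (1.5 equiv), CuBr·SMe2 (10 mol %), Me3SiCl (2 equiv), THF, −78 °C; then 1 M HCl, 0 °C
Reagents that add atoms: none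
Why: Copper-catalysed conjugate addition of a Grignard reagent, with the enolate trapped as silyl enol ether 3 so that it cannot equilibrate and expel the silyloxy group; brief acid hydrolyses 3 to the ketone. The aryl group should enter trans to the bulky C4 silyloxy group, which sets the future C6 centre by substrate control.

Step 2
Reactants: 4 (3R,4S)-4-[(tert-butyldimethylsilyl)oxy]-3-(3,4-dimethoxyphenyl)cyclopentan-1-one
Product: 5 (3R,4S)-3-(3,4-dimethoxyphenyl)-4-hydroxycyclopentan-1-one
Conditions: 48% aq. HF, MeCN, 0 °C → rt
Reagents that add atoms: none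
Why: Acidic fluoride cleavage of a secondary silyl ether; no base is present, so the β-hydroxy ketone is not epimerised and the aryl centre is untouched.

Step 3
Reactants: 5 (3R,4S)-3-(3,4-dimethoxyphenyl)-4-hydroxycyclopentan-1-one
Product: 7 (4S)-4-(3,4-dimethoxyphenyl)cyclopent-2-en-1-one, via secondary mesylate 6 (not isolated)
Conditions: MeSO2Cl (1.3 equiv), Et3N (3 equiv), CH2Cl2, −30 → 0 °C; cold aqueous work-up
Reagents that add atoms: none
Why: Mesylation and E1cB elimination of a β-sulfonyloxy ketone; the leaving group is β only to the CH2 remote from the aryl carbon, so the double bond can form in one position only. A weak amine at low temperature is chosen so that the acidic C4–H of the product is not removed.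

Step 4
Reactants: 7 (4S)-4-(3,4-dimethoxyphenyl)cyclopent-2-en-1-one
Product: 8 (4S)-4-(3,4-dimethoxyphenyl)-2-iodocyclopent-2-en-1-one
Conditions: I2 (1.5 equiv), pyridine–CH2Cl2 (1:1), 0 °C → rt, dark
Reagents that add atoms: iodine, II
Why: α-Iodination of an enone by the addition–iodination–elimination sequence (pyridine adds to the β-carbon, the enolate is iodinated, pyridine is expelled). Pyridine is too weak a base to touch the C4–H.

Step 5
Reactants: 9 methoxyacetic acid
Product: 10 tert-butyl methoxyacetate
Conditions: 2-methylpropene (excess), H2SO4 (cat.), CH2Cl2, sealed vessel, rt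
Reagents that add atoms: 2-methylpropene, C=C(C)C
Why: Acid-catalysed addition of a carboxylic acid to isobutene, the standard tert-butyl ester synthesis; nothing else in 9 reacts.

Step 6
Reactants: 10 tert-butyl methoxyacetate; 11 ethyl formate
Product: 12 tert-butyl (2E)-3-hydroxy-2-methoxyprop-2-enoate (hydrogen-bonded enol form of tert-butyl 2-formyl-2-methoxyacetate)
Conditions: LiN(i-Pr)2 (1.1 equiv), THF, −78 °C; 11 (1.5 equiv), −78 → 0 °C; 1 M HCl to pH 4
Reagents that add atoms: none
Why: Crossed Claisen condensation of a kinetically deprotonated tert-butyl ester with a non-enolisable formate. The tert-butyl ester does not self-condense or transesterify, and the acidic product is held as its salt until work-up.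

Step 7
Reactants: 12 tert-butyl (2E)-3-hydroxy-2-methoxyprop-2-enoate
Product: 14 tert-butyl (2E)-2-methoxy-3-{[(trifluoromethyl)sulfonyl]oxy}prop-2-enoate, via sodium enolate 13 (not isolated)
Conditions: NaH (1.1 equiv), Et2O, 0 °C; (CF3SO2)2O (1.1 equiv), −78 → 0 °C
Reagents that add atoms: trifluoromethanesulfonic anhydride, O=S(=O)(OS(=O)(=O)C(F)(F)F)C(F)(F)F
Why: Chelation-controlled enol triflation of a β-dicarbonyl compound. In a weakly coordinating solvent sodium bridges the formyl oxygen and the ester carbonyl in 13, so sulfonylation should fix the triflate cis to the ester (E).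

Step 8
Reactants: 14 tert-butyl (2E)-2-methoxy-3-{[(trifluoromethyl)sulfonyl]oxy}prop-2-enoate
Product: 15 tert-butyl (2E)-2-methoxy-3-(trimethylstannyl)prop-2-enoate
Conditions: Me3SnSnMe3 (1.3 equiv), Pd(PPh3)4 (5 mol %), LiCl (5 equiv), THF, 60 °C
Reagents that add atoms: hexamethyldistannane, C[Sn](C)(C)[Sn](C)(C)C
Why: Palladium-catalysed stannylation of an alkenyl triflate with a distannane; oxidative addition, transmetalation and reductive elimination all proceed with retention, so tin stays cis to the ester.

Step 9
Reactants: 8 (4S)-4-(3,4-dimethoxyphenyl)-2-iodocyclopent-2-en-1-one; 15 tert-butyl (2E)-2-methoxy-3-(trimethylstannyl)prop-2-enoate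
Product: 16 tert-butyl (2E)-3-[(3S)-3-(3,4-dimethoxyphenyl)-5-oxocyclopent-1-en-1-yl]-2-methoxyprop-2-enoate
Conditions: Pd2(dba)3 (2.5 mol %), AsPh3 (20 mol %), CuI (10 mol %), DMF, rt → 40 °C, dark
Reagents that add atoms: none
Why: Stille coupling of an α-iodoenone with an alkenylstannane; the weak ligand and the copper co-catalyst speed up transmetalation of the electron-poor stannane. The medium is neutral, so the C6–H is safe, and the alkene geometry is transferred unchanged.

Step 10
Reactants: 16 tert-butyl (2E)-3-[(3S)-3-(3,4-dimethoxyphenyl)-5-oxocyclopent-1-en-1-yl]-2-methoxyprop-2-enoate; 17 lithium dimethylcuprate; 18 allyl bromide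
Product: 20 tert-butyl (2E)-3-[(1S,4S,5R)-4-(3,4-dimethoxyphenyl)-5-methyl-2-oxo-1-(prop-2-en-1-yl)cyclopentyl]-2-methoxyprop-2-enoate, via C1 lithium enolate 19 (not isolated)
Conditions: 17 (1.3 equiv, from CuI and MeLi, Et2O, 0 °C), THF, −78 °C; then DMPU (5 equiv), 18 (5 equiv), −78 → −40 °C; aq. NH4Cl/NH3
Reagents that add atoms: none
Why: The cuprate forms a π-complex with the C1=C7 bond of 16, oxidative addition gives a β-cuprio enolate of trivalent copper and reductive elimination forms C7–CH3, leaving lithium enolate 19 and MeCu; the closest known reaction type is the vicinal difunctionalisation of cyclopentenones by organocuprate conjugate addition and alkylation of the resulting enolate. No ring is closed in this step. C7 is the β-carbon of the ketone and the δ-carbon of the dienoate, so both acceptors direct the nucleophile to the same carbon, while C2 is the electron-rich β-carbon of an enol ether and should stay untouched. The new C7 centre is controlled by the C6 aryl group, which shields one face of the flat enone so that methyl enters trans to it. In 19 the charge sits mainly on the ketone oxygen because the tert-butyl ester is the weaker acceptor, so allyl bromide activated by DMPU should alkylate C1, the α-carbon of the ketone enolate, and not C3, which is hindered by methoxy and the tert-butyl ester. The quaternary C1 centre is controlled by the adjacent C7 methyl group: the electrophile approaches the enolate face anti to it, which places allyl trans and the acrylate arm cis to methyl. The step needs site selectivity (C7 over C2), C- over O-alkylation (an O-allyl dienol ether would give the same product by [3,3] shift to C1) and retention of the acrylate geometry, which the low temperature and the largely localised C2=C3 bond should secure. The tert-butyl ester is essential because the neighbouring enolate oxygen cannot acylate itself on it, whereas an aryl ester would be converted into a fused 2-pyranone.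

Step 11
Reactants: 20 tert-butyl (2E)-3-[(1S,4S,5R)-4-(3,4-dimethoxyphenyl)-5-methyl-2-oxo-1-(prop-2-en-1-yl)cyclopentyl]-2-methoxyprop-2-enoate
Product: 21 (2E)-3-[(1S,4S,5R)-4-(3,4-dimethoxyphenyl)-5-methyl-2-oxo-1-(prop-2-en-1-yl)cyclopentyl]-2-methoxyprop-2-enoic acid
Conditions: CF3CO2H–CH2Cl2 (1:4), 1,3-dimethoxybenzene (3 equiv), 0 °C → rt
Reagents that add atoms: none
Why: Acidolysis of a tert-butyl ester. The more nucleophilic scavenger keeps the tert-butyl cation away from the veratryl ring, and the electron-poor α-methoxyacrylate, the ketone and the terminal alkene should tolerate anhydrous acid.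

Step 12
Reactants: 21 (2E)-3-[(1S,4S,5R)-4-(3,4-dimethoxyphenyl)-5-methyl-2-oxo-1-(prop-2-en-1-yl)cyclopentyl]-2-methoxyprop-2-enoic acid
Product: 22 phenyl (2E)-3-[(1S,4S,5R)-4-(3,4-dimethoxyphenyl)-5-methyl-2-oxo-1-(prop-2-en-1-yl)cyclopentyl]-2-methoxyprop-2-enoate
Conditions: PhOH (1.5 equiv), EDC·HCl (1.5 equiv), DMAP (0.2 equiv), CH2Cl2, 0 °C → rt
Reagents that add atoms: phenol, Oc1ccccc1
Why: Steglich esterification. Excess phenol and the acyl-transfer catalyst should intercept the activated acid before the ketone can, and no stereocentre is α to an acidic position under these conditions.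

Step 13
Reactants: 22 phenyl (2E)-3-[(1S,4S,5R)-4-(3,4-dimethoxyphenyl)-5-methyl-2-oxo-1-(prop-2-en-1-yl)cyclopentyl]-2-methoxyprop-2-enoate
Product: 24 kadsurenin D, (1S,5S,6R,7R)-6-(3,4-dimethoxyphenyl)-3-methoxy-7-methyl-1-(prop-2-en-1-yl)bicyclo[3.2.1]oct-2-ene-4,8-dione, via C5 lithium enolate 23 (not isolated)
Conditions: LiN(SiMe3)2 (1.2 equiv), THF, −78 → −20 °C; AcOH (2 equiv), −78 °C, then pH 7 buffer
Reagents that add atoms: none
Why: Intramolecular Claisen (Dieckmann-type) acylation in the 6-(enolendo)-exo-trig mode. C5 is the only enolisable position of the C8 ketone, and the lithium enolate attacks the aryl ester carbon C4 from the face that carries the arm, which fixes C5. Phenoxide is expelled irreversibly and is too weak to cleave the product; it can also reopen any O-acylated enol lactone, so the C-acylated diketone should be the sink.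

## Compound list

1 | (4S)-4-[(tert-butyldimethylsilyl)oxy]cyclopent-2-en-1-one | O=C1C=C[C@@H](O[Si](C)(C)C(C)(C)C)C1 | starting material
2 | (3,4-dimethoxyphenyl)magnesium bromide | COc1ccc([Mg]Br)cc1OC | starting material
3 | tert-butyl{[(1S,2R)-2-(3,4-dimethoxyphenyl)-4-[(trimethylsilyl)oxy]cyclopent-3-en-1-yl]oxy}dimethylsilane | C[Si](C)(C)OC1=C[C@H](c2ccc(OC)c(OC)c2)[C@@H](O[Si](C)(C)C(C)(C)C)C1 | intermediate
4 | (3R,4S)-4-[(tert-butyldimethylsilyl)oxy]-3-(3,4-dimethoxyphenyl)cyclopentan-1-one | O=C1C[C@H](c2ccc(OC)c(OC)c2)[C@@H](O[Si](C)(C)C(C)(C)C)C1 | intermediate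
5 | (3R,4S)-3-(3,4-dimethoxyphenyl)-4-hydroxycyclopentan-1-one | O=C1C[C@H](c2ccc(OC)c(OC)c2)[C@@H](O)C1 | intermediate
6 | (1S,2R)-2-(3,4-dimethoxyphenyl)-4-oxocyclopentyl methanesulfonate | O=C1C[C@H](c2ccc(OC)c(OC)c2)[C@@H](OS(C)(=O)=O)C1 | intermediate
7 | (4S)-4-(3,4-dimethoxyphenyl)cyclopent-2-en-1-one | O=C1C=C[C@@H](c2ccc(OC)c(OC)c2)C1 | intermediate
8 | (4S)-4-(3,4-dimethoxyphenyl)-2-iodocyclopent-2-en-1-one | O=C1C(I)=C[C@@H](c2ccc(OC)c(OC)c2)C1 | intermediate
9 | methoxyacetic acid | COCC(=O)O | starting material
10 | tert-butyl methoxyacetate | COCC(=O)OC(C)(C)C | intermediate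
11 | ethyl formate | CCOC=O | starting material
12 | tert-butyl (2E)-3-hydroxy-2-methoxyprop-2-enoate | O/C=C(/OC)C(=O)OC(C)(C)C | intermediate
13 | sodium (1E)-3-tert-butoxy-2-methoxy-3-oxoprop-1-en-1-olate | [Na+].[O-]/C=C(/OC)C(=O)OC(C)(C)C | intermediate
14 | tert-butyl (2E)-2-methoxy-3-{[(trifluoromethyl)sulfonyl]oxy}prop-2-enoate | O=S(=O)(O/C=C(/OC)C(=O)OC(C)(C)C)C(F)(F)F | intermediate
15 | tert-butyl (2E)-2-methoxy-3-(trimethylstannyl)prop-2-enoate | C[Sn](C)(C)/C=C(/OC)C(=O)OC(C)(C)C | intermediate
16 | tert-butyl (2E)-3-[(3S)-3-(3,4-dimethoxyphenyl)-5-oxocyclopent-1-en-1-yl]-2-methoxyprop-2-enoate | O=C1C(/C=C(/OC)C(=O)OC(C)(C)C)=C[C@@H](c2ccc(OC)c(OC)c2)C1 | intermediate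
17 | lithium dimethylcuprate | [Li+].C[Cu-]C | starting material
18 | allyl bromide | C=CCBr | starting material
19 | lithium (3R,4S)-2-[(1E)-3-tert-butoxy-2-methoxy-3-oxoprop-1-en-1-yl]-4-(3,4-dimethoxyphenyl)-3-methylcyclopent-1-en-1-olate | [Li+].[O-]C1=C(/C=C(/OC)C(=O)OC(C)(C)C)[C@H](C)[C@@H](c2ccc(OC)c(OC)c2)C1 | intermediate
20 | tert-butyl (2E)-3-[(1S,4S,5R)-4-(3,4-dimethoxyphenyl)-5-methyl-2-oxo-1-(prop-2-en-1-yl)cyclopentyl]-2-methoxyprop-2-enoate | O=C1[C@](CC=C)(/C=C(/OC)C(=O)OC(C)(C)C)[C@H](C)[C@@H](c2ccc(OC)c(OC)c2)C1 | intermediate
21 | (2E)-3-[(1S,4S,5R)-4-(3,4-dimethoxyphenyl)-5-methyl-2-oxo-1-(prop-2-en-1-yl)cyclopentyl]-2-methoxyprop-2-enoic acid | O=C1[C@](CC=C)(/C=C(/OC)C(=O)O)[C@H](C)[C@@H](c2ccc(OC)c(OC)c2)C1 | intermediate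
22 | phenyl (2E)-3-[(1S,4S,5R)-4-(3,4-dimethoxyphenyl)-5-methyl-2-oxo-1-(prop-2-en-1-yl)cyclopentyl]-2-methoxyprop-2-enoate | O=C1[C@](CC=C)(/C=C(/OC)C(=O)Oc2ccccc2)[C@H](C)[C@@H](c2ccc(OC)c(OC)c2)C1 | intermediate
23 | lithium (3R,4R,5S)-3-(3,4-dimethoxyphenyl)-5-[(1E)-2-methoxy-3-oxo-3-phenoxyprop-1-en-1-yl]-4-methyl-5-(prop-2-en-1-yl)cyclopent-1-en-1-olate | [Li+].[O-]C1=C[C@H](c2ccc(OC)c(OC)c2)[C@@H](C)[C@@]1(CC=C)/C=C(/OC)C(=O)Oc1ccccc1 | intermediate
24 | kadsurenin D, (1S,5S,6R,7R)-6-(3,4-dimethoxyphenyl)-3-methoxy-7-methyl-1-(prop-2-en-1-yl)bicyclo[3.2.1]oct-2-ene-4,8-dione | C=CC[C@]12C=C(OC)C(=O)[C@H](C1=O)[C@H](c1ccc(OC)c(OC)c1)[C@H]2C | target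

## Step count and least certain steps

Total: 13 steps. Longest linear sequence: 9 steps (steps 1–4 or 5–8, then 9–13).

**Step 10 (key step).** The delocalised anion 19 may be alkylated at C3 or at oxygen instead of C1. Rotation about the C2–C3 bond of the anion may erode the E geometry, and an arm with the ester trans to the ring cannot close later. A slow alkylation of this hindered, stabilised enolate would give time for both. Fallback, from 16 back to 20: the cuprate addition is run as before, but 19 is trapped at −78 °C with allyl chloroformate, which acylates oxygen fast, to give allyl (3R,4S)-2-[(1E)-3-tert-butoxy-2-methoxy-3-oxoprop-1-en-1-yl]-4-(3,4-dimethoxyphenyl)-3-methylcyclopent-1-en-1-yl carbonate F1. After isolation, Pd(PPh3)4 (cat.) in THF at rt ionises F1, carbon dioxide is lost, and the tight π-allylpalladium/enolate ion pair recombines at carbon (Tsuji–Trost type decarboxylative allylation). A soft stabilised enolate is the ideal nucleophile for this, it is never long-lived, and attack anti to the C7 methyl should again give 20.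

**Step 13.** The enolate may be acylated on oxygen to give a six-membered enol lactone. The strained, non-enolisable diketone may also be cleaved by retro-Claisen attack of phenoxide, amide or hydroxide during the reaction or the quench. Fallback, from 21 back to 24: acid 21 is coupled with N,O-dimethylhydroxylamine hydrochloride (EDC·HCl, i-Pr2NEt, CH2Cl2) to (2E)-3-[(1S,4S,5R)-4-(3,4-dimethoxyphenyl)-5-methyl-2-oxo-1-(prop-2-en-1-yl)cyclopentyl]-N,2-dimethoxy-N-methylprop-2-enamide F2. Treatment of F2 with LiN(SiMe3)2 in THF (−78 → 0 °C) and an acetic acid quench should give 24. Attack by oxygen on this amide is unproductive because no leaving group can depart. Attack by C5 gives a lithium-chelated tetrahedral adduct that releases no nucleophile until it is protonated, so neither side reaction has a pathway.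

**Step 7.** If sulfonylation does not go through the chelate, or the enolate geometry equilibrates, a mixture of geometric isomers results and is carried into 16. Fallback, from 12 back to 16: chelation-controlled tosylation (TsCl, Me2NCH2CH2NMe2, LiCl, MeCN, 0 °C) gives tert-butyl (2E)-2-methoxy-3-{[(4-methylphenyl)sulfonyl]oxy}prop-2-enoate F3. Miyaura borylation (bis(pinacolato)diboron, PdCl2(dppf), KOAc, dioxane, 80 °C) gives tert-butyl (2E)-2-methoxy-3-(4,4,5,5-tetramethyl-1,3,2-dioxaborolan-2-yl)prop-2-enoate F4. Suzuki–Miyaura coupling of F4 with 8 (Pd(PPh3)4, K3PO4, THF–H2O, rt) gives 16 without tin.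

**Step 3.** The C4–H of 7 is allylic, benzylic and γ to the ketone. The amine may remove it, which would racemise the centre or move the double bond into conjugation with the arene. Fallback: this one replaces the sequence from 1 and 2. It sets out from commercial cyclopent-2-en-1-one and 3,4-dimethoxyphenylboronic acid and comes back to the route at 7. Rhodium-catalysed conjugate arylation (Rh(acac)(C2H4)2, (R)-BINAP, dioxane–H2O, 100 °C) gives (3R)-3-(3,4-dimethoxyphenyl)cyclopentan-1-one F5. Kinetic enolisation on the less hindered side (LiN(i-Pr)2, Me3SiCl, THF, −78 °C) gives {[(4R)-4-(3,4-dimethoxyphenyl)cyclopent-1-en-1-yl]oxy}trimethylsilane F6. Saegusa–Ito oxidation (Pd(OAc)2, MeCN, rt), which is neutral, gives 7. The regioisomeric silyl enol ether leads to an achiral conjugated enone that would be removed by chromatography, so imperfect regioselectivity costs material, not purity.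

## Further compounds

F1 | step 10 | allyl (3R,4S)-2-[(1E)-3-tert-butoxy-2-methoxy-3-oxoprop-1-en-1-yl]-4-(3,4-dimethoxyphenyl)-3-methylcyclopent-1-en-1-yl carbonate | C=CCOC(=O)OC1=C(/C=C(/OC)C(=O)OC(C)(C)C)[C@H](C)[C@@H](c2ccc(OC)c(OC)c2)C1
F2 | step 13 | (2E)-3-[(1S,4S,5R)-4-(3,4-dimethoxyphenyl)-5-methyl-2-oxo-1-(prop-2-en-1-yl)cyclopentyl]-N,2-dimethoxy-N-methylprop-2-enamide | O=C1[C@](CC=C)(/C=C(/OC)C(=O)N(C)OC)[C@H](C)[C@@H](c2ccc(OC)c(OC)c2)C1
F3 | step 7 | tert-butyl (2E)-2-methoxy-3-{[(4-methylphenyl)sulfonyl]oxy}prop-2-enoate | Cc1ccc(S(=O)(=O)O/C=C(/OC)C(=O)OC(C)(C)C)cc1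
F4 | step 7 | tert-butyl (2E)-2-methoxy-3-(4,4,5,5-tetramethyl-1,3,2-dioxaborolan-2-yl)prop-2-enoate | CC1(C)OB(/C=C(/OC)C(=O)OC(C)(C)C)OC1(C)C
F5 | step 3 | (3R)-3-(3,4-dimethoxyphenyl)cyclopentan-1-one | O=C1CC[C@@H](c2ccc(OC)c(OC)c2)C1
F6 | step 3 | {[(4R)-4-(3,4-dimethoxyphenyl)cyclopent-1-en-1-yl]oxy}trimethylsilane | C[Si](C)(C)OC1=CC[C@@H](c2ccc(OC)c(OC)c2)C1
A1 | alternative 1 | 1-allyl-4-hydroxybicyclo[3.2.1]octane-7,8-dione | C=CC[C@]12CC[C@H](O)[C@H](C1=O)CC2=O
A2 | alternative 1 | 2-allylcyclopentane-1,3-dione | C=CCC1C(=O)CCC1=O
A3 | alternative 1 | acrolein | C=CC=O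
A4 | alternative 2 | 1-allyl-4-[(tert-butyldimethylsilyl)oxy]-6-(3,4-dimethoxyphenyl)-3-methoxy-7-methylbicyclo[3.2.1]oct-2-en-8-one | C=CC[C@]12C=C(OC)[C@H](O[Si](C)(C)C(C)(C)C)[C@H](C1=O)[C@H](c1ccc(OC)c(OC)c1)[C@H]2C
A5 | alternative 2 | 2-allyl-5-{(2E)-3-bromo-1-[(tert-butyldimethylsilyl)oxy]-2-methoxyprop-2-en-1-yl}-4-(3,4-dimethoxyphenyl)-3-methylcyclopentan-1-one (configured as A4 at C4 to C7, both C1 epimers) | Br/C=C(/OC)[C@H](O[Si](C)(C)C(C)(C)C)[C@@H]1C(=O)C(CC=C)[C@H](C)[C@H]1c2ccc(OC)c(OC)c2
A6 | alternative 3 | methyl 3-[1-allyl-4-(3,4-dimethoxyphenyl)-5-methyl-2-oxocyclopentyl]propanoate | O=C1[C@](CC=C)(CCC(=O)OC)[C@H](C)[C@@H](c2ccc(OC)c(OC)c2)C1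
A7 | alternative 3 | methyl (4E)-4-[(2E)-3-(3,4-dimethoxyphenyl)prop-2-enoyl]hex-4-enoate | C/C=C(\CCC(=O)OC)C(=O)/C=C/c1ccc(OC)c(OC)c1
A8 | alternative 3 | allyltrimethylsilane | C=CC[Si](C)(C)C
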